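The isoflavone is disconnected at C4a–C5 in ring A and at O1–C2 in ring C. In ring A the oxygens sit on C5, C7 and C8a, mutually meta, and C4a, between two of them, holds the C4 carbonyl; this is the imprint of a linear 3,5,7-triketo ester closed by Claisen condensation. The precursor is that open chain, whose last ketone is flanked by a tertiary carbon bearing ring B and a dimethyl acetal, the latent C2. Mg(OMe)2 folds the chain into ring A; acidifying the same flask lets the C8a phenol capture the acetal carbon and expel methanol, completing ring C. Both fused rings arise in one operation, without phenol protection.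

Key step: step 8

Remark: every intermediate with the aryl-bearing sp3 carbon is handled as a racemate, because this carbon becomes sp2 C3 of the achiral target. Polycarbonyl compounds are drawn in their keto forms, and Mg(OMe)2 and LiN(i-Pr)2 are taken as commercial solutions.

Step 1
Reactants: 1 1,2,3,5-tetramethoxybenzene; 2 dimethyl oxalate
Product: 4 methyl 2-oxo-2-(2,3,4,6-tetramethoxyphenyl)acetate, via aryllithium 3 (not isolated)
Conditions: n-BuLi, THF, 0 °C to rt; cannulated into 2 (3 equiv), THF, −78 °C; 1 M HCl
Reagents that add atoms: none
Why: Directed ortho-metalation removes one of the two equivalent ring protons, each flanked by two methoxy groups, and acylation of the hindered aryllithium by excess oxalate diester at low temperature should stop at the α-keto ester because the tetrahedral adduct persists until the quench.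

Step 2
Reactants: 4 methyl 2-oxo-2-(2,3,4,6-tetramethoxyphenyl)acetate
Product: 5 methyl 2-(2,3,4,6-tetramethoxyphenyl)acetate
Conditions: Et3SiH (3 equiv), CF3CO2H/CH2Cl2, 0 °C to rt
Reagents that add atoms: none
Why: In this ionic hydrogenation, protonation and hydride transfer give the mandelate, whose benzylic cation is stabilised by two ortho and one para methoxy groups, so a second hydride transfer should complete the deoxygenation and leave the ester and aryl ethers alone.

Step 3
Reactants: 5 methyl 2-(2,3,4,6-tetramethoxyphenyl)acetate; 6 methyl formate
Product: 7 methyl 3-oxo-2-(2,3,4,6-tetramethoxyphenyl)propanoate (racemic, in equilibrium with its hydroxymethylene enol)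
Conditions: NaH, 6 (excess), cat. MeOH, THF, 0 °C to rt; cold 1 M HCl
Reagents that add atoms: none
Why: This crossed Claisen condensation uses a formate that cannot enolise and is driven by the stabilised sodium enolate of the formyl ester; the new centre is configurationally labile and racemic.

Step 4
Reactants: 7 methyl 3-oxo-2-(2,3,4,6-tetramethoxyphenyl)propanoate
Product: 8 methyl 3,3-dimethoxy-2-(2,3,4,6-tetramethoxyphenyl)propanoate (racemic)
Conditions: HC(OMe)3, MeOH, cat. p-TsOH, rt; Et3N before concentration
Reagents that add atoms: trimethyl orthoformate, COC(OC)OC; methanol, CO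
Why: In this acid-catalysed acetalisation the orthoformate scavenges water, and at room temperature in excess methanol the saturated acetal should be preferred to the enol ether because the twisted ring B lends an acrylate little conjugation; the centre forms as a racemate.

Step 5
Reactants: 8 methyl 3,3-dimethoxy-2-(2,3,4,6-tetramethoxyphenyl)propanoate
Product: 9 3,3-dimethoxy-2-(2,3,4,6-tetramethoxyphenyl)propanoic acid (racemic)
Conditions: LiOH, THF/MeOH/H2O, rt to 40 °C; 1 M HCl to pH 4 at 0 °C, immediate extraction
Reagents that add atoms: lithium hydroxide, [Li+].[OH-]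
Why: In this saponification the di-ortho-substituted aryl group cannot lie coplanar with an ester enolate, which keeps the α-proton weakly acidic and holds back β-elimination of methoxide, and the acetal, deactivated by the adjacent carboxyl, should survive a brief cold acidification.

Step 6
Reactants: 10 dehydroacetic acid (3-acetyl-4-hydroxy-6-methyl-2H-pyran-2-one)
Product: 11 methyl 3,5-dioxohexanoate
Conditions: Mg(OMe)2, MeOH, reflux; cold 2 M HCl; distillation
Reagents that add atoms: magnesium dimethoxide, C[O-].C[O-].[Mg+2]; methanol, CO
Why: Lactone methanolysis is followed by retro-Claisen loss of the 3-acetyl group as methyl acetate, and magnesium chelation of the resulting 3,5-diketo ester protects it from further cleavage.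

Step 7
Reactants: 9 3,3-dimethoxy-2-(2,3,4,6-tetramethoxyphenyl)propanoic acid; 11 methyl 3,5-dioxohexanoate
Product: 14 methyl 9,9-dimethoxy-3,5,7-trioxo-8-(2,3,4,6-tetramethoxyphenyl)nonanoate (racemic), via acyl imidazole 12 (not isolated), via trilithium trianion 13 (not isolated)
Conditions: 9, CDI, THF, rt; separately 11 (3.2 equiv), LiN(i-Pr)2 (9.8 equiv), THF, −78 to 0 °C; solution of 12 added to 13 at −78 °C, then to −30 °C; AcOH at −78 °C, pH 6 buffer; no acidic silica
Reagents that add atoms: none
Why: This is a Claisen-type C-acylation of a 1,3,5-tricarbonyl polyanion, in which the terminal carbanion, formed last and least delocalised, reacts first with the activated acyl imidazole, while the excess trianion also takes up the imidazole N–H and the new acidic methylene; the existing centre stays racemic.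

Step 8
Reactants: 14 methyl 9,9-dimethoxy-3,5,7-trioxo-8-(2,3,4,6-tetramethoxyphenyl)nonanoate
Product: 17 5,7-dihydroxy-3-(2,3,4,6-tetramethoxyphenyl)-4H-chromen-4-one, via acylphloroglucinol acetal 15 (not isolated), via 2-methoxyisoflavanone 16 (not isolated)
Conditions: Mg(OMe)2 (4 equiv), dry MeOH, rt to 60 °C; then HCl in MeOH to pH 1, 50 °C, same flask
Reagents that add atoms: none
Why: Mg(OMe)2 turns the three active methylenes of 14 into a magnesium-chelated polyenolate, whose chain carbon C6 (future C4a) adds to the ester carbonyl C1 (future C5); loss of methoxide and enolisation give the aromatic ring A of 15, an intramolecular Claisen condensation of the kind known for 3,5,7-triketo esters. Drawn from the enolate toward the chain C7 oxygen, this closure is 6-(enolexo)-exo-trig. On acidification the acetal of 15 ionises to an oxocarbenium ion, an ortho hydroxyl traps it in a 6-exo-trig closure to 16, and loss of methanol through the C4 enol sets the C2=C3 bond, which is the acid cyclisation known for 2-aryl-3,3-dimethoxy-1-(2-hydroxyphenyl)propan-1-ones. No lasting stereocentre is created, since the aryl-bearing carbon and the acetal carbon both end as sp2 centres of 17. The selectivity needed is Claisen closure over aldol addition of chain C2 to the C7 ketone, and the substrate secures it because C7 is shielded by its tertiary neighbour carrying the di-ortho-substituted ring B and is held in an enolate chelate, while aldol addition and lactonisation are reversible in methoxide and aromatisation to the phenoxide is not. The same enolate character at C7 keeps the neighbouring C–H from triggering loss of methoxide from the acetal, and the two ortho hydroxyls of 15 are equivalent, so only one chromone can form.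

Compound list
1 | 1,2,3,5-tetramethoxybenzene | COc1cc(OC)c(OC)c(OC)c1 | starting material
2 | dimethyl oxalate | COC(=O)C(=O)OC | starting material
3 | (2,3,4,6-tetramethoxyphenyl)lithium | [Li]c1c(OC)cc(OC)c(OC)c1OC | intermediate
4 | methyl 2-oxo-2-(2,3,4,6-tetramethoxyphenyl)acetate | COC(=O)C(=O)c1c(OC)cc(OC)c(OC)c1OC | intermediate
5 | methyl 2-(2,3,4,6-tetramethoxyphenyl)acetate | COC(=O)Cc1c(OC)cc(OC)c(OC)c1OC | intermediate
6 | methyl formate | COC=O | starting material
7 | methyl 3-oxo-2-(2,3,4,6-tetramethoxyphenyl)propanoate (racemic, enolisable) | COC(=O)C(C=O)c1c(OC)cc(OC)c(OC)c1OC | intermediate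
8 | methyl 3,3-dimethoxy-2-(2,3,4,6-tetramethoxyphenyl)propanoate (racemic) | COC(=O)C(C(OC)OC)c1c(OC)cc(OC)c(OC)c1OC | intermediate
9 | 3,3-dimethoxy-2-(2,3,4,6-tetramethoxyphenyl)propanoic acid (racemic) | COC(OC)C(C(=O)O)c1c(OC)cc(OC)c(OC)c1OC | intermediate
10 | dehydroacetic acid (3-acetyl-4-hydroxy-6-methyl-2H-pyran-2-one) | CC(=O)c1c(O)cc(C)oc1=O | starting material
11 | methyl 3,5-dioxohexanoate | COC(=O)CC(=O)CC(C)=O | intermediate
12 | 1-(1H-imidazol-1-yl)-3,3-dimethoxy-2-(2,3,4,6-tetramethoxyphenyl)propan-1-one (racemic) | COC(OC)C(C(=O)n1ccnc1)c1c(OC)cc(OC)c(OC)c1OC | intermediate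
13 | trilithium trianion of methyl 3,5-dioxohexanoate | [Li+].[Li+].[Li+].C=C([O-])C=C([O-])C=C([O-])OC | intermediate
14 | methyl 9,9-dimethoxy-3,5,7-trioxo-8-(2,3,4,6-tetramethoxyphenyl)nonanoate (racemic) | COC(OC)C(C(=O)CC(=O)CC(=O)CC(=O)OC)c1c(OC)cc(OC)c(OC)c1OC | intermediate
15 | 3,3-dimethoxy-2-(2,3,4,6-tetramethoxyphenyl)-1-(2,4,6-trihydroxyphenyl)propan-1-one (racemic) | COC(OC)C(C(=O)c1c(O)cc(O)cc1O)c1c(OC)cc(OC)c(OC)c1OC | intermediate
16 | 5,7-dihydroxy-2-methoxy-3-(2,3,4,6-tetramethoxyphenyl)chroman-4-one (racemic diastereomer mixture) | COC1Oc2cc(O)cc(O)c2C(=O)C1c1c(OC)cc(OC)c(OC)c1OC | intermediate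
17 | 5,7-dihydroxy-3-(2,3,4,6-tetramethoxyphenyl)-4H-chromen-4-one | COc1cc(OC)c(-c2coc3cc(O)cc(O)c3c2=O)c(OC)c1OC | target

Total step count: 8. Longest linear sequence: 7 (steps 1–5, 7 and 8); step 6 is a one-step side branch.

Steps most likely to fail

Step 8. The polyenolate may close by aldol addition of chain C2 to the C7 ketone faster than by Claisen attack on the ester. Any chain left uncyclised may also be lost on acidification, when a chain enol oxygen closes onto the acetal carbon.
The fallback is the deoxybenzoin route, which sets out from 5.
- Saponification (LiOH, aqueous THF) should give 2-(2,3,4,6-tetramethoxyphenyl)acetic acid F1.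
- Friedel–Crafts acylation of excess phloroglucinol with this acid in BF3·OEt2 at 70–80 °C should give 2-(2,3,4,6-tetramethoxyphenyl)-1-(2,4,6-trihydroxyphenyl)ethan-1-one F2.
- A Vilsmeier-type one-carbon insertion (DMF, MeSO2Cl, BF3·OEt2, 50–70 °C) formylates the active methylene and closes ring C, and the fallback comes back to the route at 17.

Step 7. Proton transfer from the α-carbon of the acyl imidazole to the very basic trianion, followed by expulsion of methoxide, may outrun addition to the hindered carbonyl.
The fallback sets out from 9 (through 12) and swaps the nucleophile for a cyclic, ester-free and less charged carbanion.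
- Commercial 4-hydroxy-6-methyl-2H-pyran-2-one with LiN(i-Pr)2 (2 equiv, THF, −78 °C) gives the dilithium dianion of 4-hydroxy-6-methyl-2H-pyran-2-one F3.
- Acylation of this dianion at its exocyclic carbon by 12 should give 6-[4,4-dimethoxy-2-oxo-3-(2,3,4,6-tetramethoxyphenyl)butyl]-4-hydroxy-2H-pyran-2-one F4.
- Lactone methanolysis with Mg(OMe)2 in MeOH at rt comes back to the route at 14, obtained as its magnesium chelate and ready for step 8.

Step 5. Hydrolysis of the hindered ester may be slow enough for β-elimination of methoxide through the ester enolate to take over, and the acetal may be cleaved during acidification.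
The fallback sets out from 8 and avoids both hydroxide and the free acid.
- Aminolysis with the aluminium amide made from AlMe3 and MeNH(OMe)·HCl (CH2Cl2, 0 °C to reflux) should give N,3,3-trimethoxy-N-methyl-2-(2,3,4,6-tetramethoxyphenyl)propanamide F5.
- This amide, whose α-proton is far less acidic and whose chelated tetrahedral adduct holds until the quench, is offered to trianion 13 in place of 12, and the fallback comes back to the route at 14.

Further compounds
F1 | step 8 | 2-(2,3,4,6-tetramethoxyphenyl)acetic acid | COc1cc(OC)c(CC(=O)O)c(OC)c1OC
F2 | step 8 | 2-(2,3,4,6-tetramethoxyphenyl)-1-(2,4,6-trihydroxyphenyl)ethan-1-one | COc1cc(OC)c(CC(=O)c2c(O)cc(O)cc2O)c(OC)c1OC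
F3 | step 7 | dilithium dianion of 4-hydroxy-6-methyl-2H-pyran-2-one | [Li+].[Li+].C=C1C=C([O-])C=C([O-])O1
F4 | step 7 | 6-[4,4-dimethoxy-2-oxo-3-(2,3,4,6-tetramethoxyphenyl)butyl]-4-hydroxy-2H-pyran-2-one (racemic) | COC(OC)C(C(=O)Cc1cc(O)cc(=O)o1)c1c(OC)cc(OC)c(OC)c1OC
F5 | step 5 | N,3,3-trimethoxy-N-methyl-2-(2,3,4,6-tetramethoxyphenyl)propanamide (racemic) | COC(OC)C(C(=O)N(C)OC)c1c(OC)cc(OC)c(OC)c1OC
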